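**Plan**

- Retrosynthesis: the C8 acetate and the C13 and C18 carboxyls go back to a C13→8α‑O δ‑lactone that carries a C18 benzyloxymethyl group and an extra 3β‑hydroxyl. This lactone is cut at C4–C5, C9–C10 and C8–O (rings A, B and the lactone ring), and the acyclic chain is cut at C11–C12.
- Enabling feature: the trans‑decalin has axial methyls on C4 and C10, an equatorial C18 carbon on C4, an equatorial side chain on C9 and an equatorial oxygen on C8 lying 1,5 to the C13 carboxyl carbon. This is the chair–chair anti‑addition pattern of (E,E)‑farnesylacetic acid oxidised at its terminal E‑methyl.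
- Forward: farnesyl bromide and the tert‑butyl acetate enolate join C11–C12; allylic oxidation, Sharpless epoxidation and O‑benzylation give the epoxy dienoate; one Lewis‑acid cascade then closes ring A, ring B and the lactone ring, in that order.
- Finish: Barton–McCombie removal of the C3 hydroxyl, lactone reduction, C13 protection, C8 acetylation, debenzylation, and oxidation of C13 and C18 to the acids.
- Stereochemistry: the absolute sense comes from the (12S,13S) epoxide made with L‑(+)‑tartrate; E‑alkene geometry and chair–chair anti addition relay it to C4, C5, C10, C9 and C8, and no later step touches these centres.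

Key step: step 6

Remark: labdane numbering and α/β descriptors (β = face of the C10 methyl) are used for the bicyclic compounds; all of them have 4β‑CH3 (C19), 5α‑H, 8β‑CH3 (C17), 9α‑H and 10β‑CH3 (C20), and the 4α substituent is C18.

Assumption: L‑(+)‑diethyl tartrate is taken to give the (2S)‑glycidol series from primary (E)‑allylic alcohols, which here is the (12S,13S) epoxide; LDA is used as a commercial solution.

**Route**

Step 1
Reactants: 1 (2E,6E)-farnesol
Product: 2 (2E,6E)-farnesyl bromide
Conditions: PBr3 (0.4 equiv), Et2O, −10 → 0 °C; used crude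
Reagents that add atoms: phosphorus tribromide, BrP(Br)Br
Why: Bromination of a primary allylic alcohol with PBr3 (SN2 on the phosphite ester) at low temperature should proceed without allylic transposition or E/Z scrambling; no stereocentre is formed.

Step 2
Reactants: 2 (2E,6E)-farnesyl bromide; 3 tert-butyl acetate
Product: 5 tert-butyl (4E,8E)-5,9,13-trimethyltetradeca-4,8,12-trienoate, via lithium tert-butyl acetate enolate 4 (not isolated)
Conditions: LDA (1.3 equiv), 3 (1.3 equiv), THF, −78 °C; then 2 (1.0 equiv), −78 → −20 °C
Reagents that add atoms: tert-butyl acetate (3), CC(=O)OC(C)(C)C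
Why: SN2 C‑alkylation of a preformed lithium ester enolate with a primary allylic bromide joins C11 to C12; excess enolate suppresses dialkylation and no stereocentre is formed.

Step 3
Reactants: 5 tert-butyl (4E,8E)-5,9,13-trimethyltetradeca-4,8,12-trienoate
Product: 6 tert-butyl (4E,8E,12E)-14-hydroxy-5,9,13-trimethyltetradeca-4,8,12-trienoate
Conditions: SeO2 (0.1 equiv), t‑BuOOH (2 equiv), salicylic acid (0.1 equiv), CH2Cl2, 0 °C → rt; stopped at partial conversion, 5 recycled
Reagents that add atoms: tert-butyl hydroperoxide, CC(C)(C)OO (oxygen atom, relayed by catalytic selenium dioxide, O=[Se]=O)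
Why: Catalytic SeO2/TBHP allylic oxidation (ene reaction, then [2,3]-sigmatropic shift) is known to select the E‑methyl of the terminal, least hindered trisubstituted alkene of farnesyl chains and to give the (E)-allylic alcohol; stopping early limits over‑oxidation.

Step 4
Reactants: 6 tert-butyl (4E,8E,12E)-14-hydroxy-5,9,13-trimethyltetradeca-4,8,12-trienoate
Product: 7 tert-butyl (4E,8E,12S,13S)-12,13-epoxy-14-hydroxy-5,9,13-trimethyltetradeca-4,8-dienoate
Conditions: Ti(OiPr)4 (0.1 equiv), L‑(+)‑diethyl tartrate (0.12 equiv), anhydrous t‑BuOOH (2 equiv), 4 Å MS, CH2Cl2, −20 °C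
Reagents that add atoms: tert-butyl hydroperoxide, CC(C)(C)OO
Why: Katsuki–Sharpless asymmetric epoxidation touches only the alkene of the allylic alcohol, and the L‑(+)‑tartrate catalyst sets both epoxide centres as the (12S,13S)-trans-epoxide, whose C12 becomes C3 (β‑oxygen) and which fixes the absolute sense of the cascade.

Step 5
Reactants: 7 tert-butyl (4E,8E,12S,13S)-12,13-epoxy-14-hydroxy-5,9,13-trimethyltetradeca-4,8-dienoate; 8 benzyl bromide
Product: 9 tert-butyl (4E,8E,12S,13S)-14-(benzyloxy)-12,13-epoxy-5,9,13-trimethyltetradeca-4,8-dienoate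
Conditions: NaH (1.2 equiv), BnBr (1.2 equiv), Bu4NI (cat.), THF, 0 °C → rt
Reagents that add atoms: benzyl bromide (8), BrCc1ccccc1
Why: Williamson etherification of the primary alkoxide caps the hydroxyl as a Lewis‑acid‑stable, chelating benzyl ether; the fully substituted C13 disfavours Payne rearrangement and the epoxide stereocentres are untouched.

Step 6
Reactants: 9 tert-butyl (4E,8E,12S,13S)-14-(benzyloxy)-12,13-epoxy-5,9,13-trimethyltetradeca-4,8-dienoate
Product: 10 18-(benzyloxy)-3β-hydroxy-14,15,16-trinorlabdan-13,8α-olide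
Conditions: SnCl4 (1.2 equiv, promoter), CH2Cl2 (0.01 M), −78 → −40 °C; aq. NaHCO3
Reagents that add atoms: none
Why: SnCl4, held in a five‑membered chelate by the epoxide and benzyl ether oxygens, weakens the C4–O bond at the tertiary epoxide carbon; the C5=C10 alkene attacks C4 anti to the leaving oxygen, the C8=C9 alkene adds to the developing C10 cation, the free ester carbonyl oxygen captures the C8 cation, and the resulting tert‑butyl oxocarbenium ion sheds isobutene to leave the δ‑lactone. This is a Lewis‑acid epoxy‑polyene cyclization with carboxyl (ester) termination, the epoxide‑initiated counterpart of the acid cyclization of farnesylacetic acid to ambreinolide‑type lactones. Ring A closes 6‑endo (both alkene carbons and both epoxide carbons in the ring), ring B closes 6‑endo‑trig, and the lactone ring closes by six‑membered O‑capture at C8 (endo with respect to the consumed C8=C9 alkene). C3 keeps the epoxide configuration (equatorial 3β‑OH); C4 is inverted by backside attack, so the E‑benzyloxymethyl group becomes equatorial 4α (C18) and the methyl axial 4β; C5 and C10 arise from anti addition across the E C5=C10 alkene in a chair (5α‑H, 10β‑CH3); C9 and C8 arise from anti addition across the E C8=C9 alkene in the second chair (9α‑H, equatorial 8α‑O, axial 8β‑CH3). The step needs opening at C4 and not C3, a complete cascade without early proton loss, and chair–chair folding; these are secured by the tertiary epoxide carbon, two nucleophilic trisubstituted alkenes placed for Markovnikov 6‑endo closure, low temperature, high dilution, and a Lewis acid sequestered at the chelating epoxide end so that the ester carbonyl stays nucleophilic. The absolute sense follows from the (12S,13S) epoxide, whose C3–O bond lies equatorial in the folded chain.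

Step 7
Reactants: 10 18-(benzyloxy)-3β-hydroxy-14,15,16-trinorlabdan-13,8α-olide
Product: 11 18-(benzyloxy)-3β-(imidazol-1-ylthiocarbonyloxy)-14,15,16-trinorlabdan-13,8α-olide
Conditions: 1,1'-thiocarbonyldiimidazole (2 equiv), DMAP (0.2 equiv), 1,2‑dichloroethane, 80 °C
Reagents that add atoms: 1,1'-thiocarbonyldiimidazole, S=C(n1ccnc1)n1ccnc1
Why: Thioacylation of the equatorial 3β‑hydroxyl (first half of the Barton–McCombie deoxygenation) runs under neutral conditions that spare the lactone and the benzyl ether; the C3 configuration is retained.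

Step 8
Reactants: 11 18-(benzyloxy)-3β-(imidazol-1-ylthiocarbonyloxy)-14,15,16-trinorlabdan-13,8α-olide
Product: 12 18-(benzyloxy)-14,15,16-trinorlabdan-13,8α-olide
Conditions: Bu3SnH (1.5 equiv), AIBN (0.1 equiv), toluene, 110 °C
Reagents that add atoms: none
Why: Barton–McCombie radical deoxygenation (stannyl radical addition to C=S, β‑scission to the secondary C3 radical, hydrogen transfer from Bu3SnH) removes the oxygen, so C3 ceases to be a stereocentre while quaternary C4 and all other centres stay untouched.

Step 9
Reactants: 12 18-(benzyloxy)-14,15,16-trinorlabdan-13,8α-olide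
Product: 13 18-(benzyloxy)-14,15,16-trinorlabdane-8α,13-diol
Conditions: LiAlH4 (1.5 equiv), THF, 0 °C → rt; aqueous NaOH work‑up
Reagents that add atoms: none
Why: Hydride reduction of the lactone carbonyl releases the primary C13 alcohol and the tertiary C8 alcohol without breaking the C8–O bond, so the 8α configuration is retained; the benzyl ether is inert.

Step 10
Reactants: 13 18-(benzyloxy)-14,15,16-trinorlabdane-8α,13-diol; 8 benzyl bromide
Product: 14 13,18-bis(benzyloxy)-14,15,16-trinorlabdan-8α-ol
Conditions: NaH (1.2 equiv), BnBr (1.1 equiv), Bu4NI (cat.), THF, 0 °C → rt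
Reagents that add atoms: benzyl bromide (8), BrCc1ccccc1
Why: Williamson etherification is selective for the unhindered primary C13 alkoxide over the hindered tertiary C8 hydroxyl, so C13 is masked while C8 is acylated; no stereocentre changes.

Step 11
Reactants: 14 13,18-bis(benzyloxy)-14,15,16-trinorlabdan-8α-ol; 15 acetyl chloride
Product: 16 13,18-bis(benzyloxy)-14,15,16-trinorlabdan-8α-yl acetate
Conditions: AcCl (5 equiv), N,N‑dimethylaniline (6 equiv), CH2Cl2, 0 °C → rt
Reagents that add atoms: acetyl chloride (15), CC(Cl)=O
Why: Acylation with acetyl chloride buffered by the weak base N,N‑dimethylaniline is the standard esterification of the hindered tertiary C8 hydroxyl of labdan‑8‑ols such as sclareol and suppresses acid‑induced dehydration; the C8–O bond is not broken, so configuration is retained.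

Step 12
Reactants: 16 13,18-bis(benzyloxy)-14,15,16-trinorlabdan-8α-yl acetate
Product: 17 8α-acetoxy-14,15,16-trinorlabdane-13,18-diol
Conditions: H2 (1 atm), 10% Pd/C, EtOAc, rt
Reagents that add atoms: none
Why: Catalytic hydrogenolysis cleaves both benzyl ethers to the primary alcohols at C13 and C18; the tertiary acetate and the saturated skeleton are inert.

Step 13
Reactants: 17 8α-acetoxy-14,15,16-trinorlabdane-13,18-diol
Product: 18 8α-acetoxy-14,15,16-trinorlabdane-13,18-dioic acid
Conditions: TEMPO (0.2 equiv), NaOCl (cat.), NaClO2 (5 equiv), MeCN / phosphate buffer pH 6.7, 35 °C; then acidify to pH 3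
Reagents that add atoms: sodium chlorite, [Na+].[O-]Cl=O
Why: One‑pot TEMPO/hypochlorite/chlorite oxidation (oxoammonium oxidation, then Pinnick‑type chlorite oxidation at the aldehyde stage) converts both primary alcohols into carboxylic acids near neutral pH, where the tertiary acetate survives; C4 is quaternary, so nothing can epimerise.

**Compound list**

1 | (2E,6E)-farnesol | CC(C)=CCC/C(C)=C/CC/C(C)=C/CO | starting material
2 | (2E,6E)-farnesyl bromide | CC(C)=CCC/C(C)=C/CC/C(C)=C/CBr | intermediate
3 | tert-butyl acetate | CC(=O)OC(C)(C)C | starting material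
4 | lithium tert-butyl acetate enolate (lithium 1-tert-butoxyethen-1-olate; not isolated) | [Li+].[O-]C(=C)OC(C)(C)C | intermediate
5 | tert-butyl (4E,8E)-5,9,13-trimethyltetradeca-4,8,12-trienoate | CC(C)(C)OC(=O)CC/C=C(\C)CC/C=C(\C)CCC=C(C)C | intermediate
6 | tert-butyl (4E,8E,12E)-14-hydroxy-5,9,13-trimethyltetradeca-4,8,12-trienoate | CC(C)(C)OC(=O)CC/C=C(\C)CC/C=C(\C)CC/C=C(\C)CO | intermediate
7 | tert-butyl (4E,8E,12S,13S)-12,13-epoxy-14-hydroxy-5,9,13-trimethyltetradeca-4,8-dienoate | CC(C)(C)OC(=O)CC/C=C(\C)CC/C=C(\C)CC[C@@H]1O[C@@]1(C)CO | intermediate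
8 | benzyl bromide | BrCc1ccccc1 | starting material
9 | tert-butyl (4E,8E,12S,13S)-14-(benzyloxy)-12,13-epoxy-5,9,13-trimethyltetradeca-4,8-dienoate (trans-epoxide; key-step precursor) | CC(C)(C)OC(=O)CC/C=C(\C)CC/C=C(\C)CC[C@@H]1O[C@@]1(C)COCc1ccccc1 | intermediate
10 | 18-(benzyloxy)-3β-hydroxy-14,15,16-trinorlabdan-13,8α-olide (key-step product) | O=C3O[C@]1(C)CC[C@@H]2[C@](C)(CC[C@H](O)[C@@]2(C)COCc4ccccc4)[C@H]1CC3 | intermediate
11 | 18-(benzyloxy)-3β-(imidazol-1-ylthiocarbonyloxy)-14,15,16-trinorlabdan-13,8α-olide | O=C3O[C@]1(C)CC[C@@H]2[C@](C)(CC[C@H](OC(=S)n5ccnc5)[C@@]2(C)COCc4ccccc4)[C@H]1CC3 | intermediate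
12 | 18-(benzyloxy)-14,15,16-trinorlabdan-13,8α-olide | O=C3O[C@]1(C)CC[C@@H]2[C@](C)(CCC[C@@]2(C)COCc4ccccc4)[C@H]1CC3 | intermediate
13 | 18-(benzyloxy)-14,15,16-trinorlabdane-8α,13-diol | O[C@]1(C)CC[C@@H]2[C@](C)(CCC[C@@]2(C)COCc3ccccc3)[C@H]1CCCO | intermediate
14 | 13,18-bis(benzyloxy)-14,15,16-trinorlabdan-8α-ol | O[C@]1(C)CC[C@@H]2[C@](C)(CCC[C@@]2(C)COCc3ccccc3)[C@H]1CCCOCc4ccccc4 | intermediate
15 | acetyl chloride | CC(Cl)=O | starting material
16 | 13,18-bis(benzyloxy)-14,15,16-trinorlabdan-8α-yl acetate | CC(=O)O[C@]1(C)CC[C@@H]2[C@](C)(CCC[C@@]2(C)COCc3ccccc3)[C@H]1CCCOCc4ccccc4 | intermediate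
17 | 8α-acetoxy-14,15,16-trinorlabdane-13,18-diol | CC(=O)O[C@]1(C)CC[C@@H]2[C@](C)(CCC[C@@]2(C)CO)[C@H]1CCCO | intermediate
18 | 8α-acetoxy-14,15,16-trinorlabdane-13,18-dioic acid (CNP0196050.1) | CC(=O)O[C@]1(C)CC[C@@H]2[C@](C)(CCC[C@@]2(C)C(=O)O)[C@H]1CCC(=O)O | target

**Step count and risks**

Total steps: 13. Longest linear sequence: 13 steps (1 → 18).

Steps most likely to fail:

1. Step 6. The cascade may end by proton loss before the ester carbonyl reaches the C8 cation, or the activated epoxide may rearrange by a 1,2‑hydride shift without alkene participation. Fallback (two‑stage closure): setting out from 9, the carbocyclization is run deliberately as an alkene‑terminated bicyclization (MeAlCl2, 3 equiv, CH2Cl2, −78 °C, ester fully complexed). This should give tert-butyl 18-(benzyloxy)-3β-hydroxy-14,15,16-trinorlabd-8(17)-en-13-oate F1 together with its endocyclic double‑bond isomers, all of which lead to the same C8 cation. The mixture is then treated with p‑TsOH·H2O in toluene at 60 °C, where Markovnikov protonation and equilibrating lactonization with loss of isobutene should give the trans‑fused lactone, returning to the route at 10.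

2. Step 3. Allylic oxidation may be unselective (attack at internal allylic positions, over‑oxidation to the enal) and conversion low. Fallback (terminal degradation and rebuild): setting out from 5, terminal‑selective bromohydrin formation (NBS, THF–H2O, 0 °C) should give tert-butyl (4E,8E)-12-bromo-13-hydroxy-5,9,13-trimethyltetradeca-4,8-dienoate F2. This is closed with K2CO3 in MeOH to racemic tert-butyl (4E,8E)-12,13-epoxy-5,9,13-trimethyltetradeca-4,8-dienoate F3. Periodic acid cleavage (H5IO6, THF–H2O, 0 °C) gives tert-butyl (4E,8E)-5,9-dimethyl-12-oxododeca-4,8-dienoate F4. Wittig olefination with 2‑(triphenylphosphoranylidene)propanal (toluene, 90 °C) gives tert-butyl (4E,8E,12E)-5,9,13-trimethyl-14-oxotetradeca-4,8,12-trienoate F5. Luche reduction (NaBH4, CeCl3·7H2O, MeOH, 0 °C) returns to the route at 6.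

3. Step 11. The tertiary C8–O bond may ionise under the acidic by‑product (E1 dehydration), or acyl transfer to the hindered hydroxyl may fail. Fallback (acylation through a preformed metal alkoxide, no acid present): setting out from 14, deprotonation with n‑BuLi (1.1 equiv, THF, −78 °C) gives lithium 13,18-bis(benzyloxy)-14,15,16-trinorlabdan-8α-olate F6, which is quenched with acetic anhydride (3 equiv, −78 → 0 °C), returning to the route at 16.

Further compounds
F1 | step 6 | tert-butyl 18-(benzyloxy)-3β-hydroxy-14,15,16-trinorlabd-8(17)-en-13-oate | C=C1CC[C@@H]2[C@](C)(CC[C@H](O)[C@@]2(C)COCc3ccccc3)[C@H]1CCC(=O)OC(C)(C)C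
F2 | step 3 | tert-butyl (4E,8E)-12-bromo-13-hydroxy-5,9,13-trimethyltetradeca-4,8-dienoate (racemic) | CC(C)(C)OC(=O)CC/C=C(\C)CC/C=C(\C)CCC(Br)C(C)(C)O
F3 | step 3 | tert-butyl (4E,8E)-12,13-epoxy-5,9,13-trimethyltetradeca-4,8-dienoate (racemic) | CC(C)(C)OC(=O)CC/C=C(\C)CC/C=C(\C)CCC1OC1(C)C
F4 | step 3 | tert-butyl (4E,8E)-5,9-dimethyl-12-oxododeca-4,8-dienoate | CC(C)(C)OC(=O)CC/C=C(\C)CC/C=C(\C)CCC=O
F5 | step 3 | tert-butyl (4E,8E,12E)-5,9,13-trimethyl-14-oxotetradeca-4,8,12-trienoate | CC(C)(C)OC(=O)CC/C=C(\C)CC/C=C(\C)CC/C=C(\C)C=O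
F6 | step 11 | lithium 13,18-bis(benzyloxy)-14,15,16-trinorlabdan-8α-olate | [Li+].[O-][C@]1(C)CC[C@@H]2[C@](C)(CCC[C@@]2(C)COCc3ccccc3)[C@H]1CCCOCc4ccccc4
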